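**Retrosynthetic overview**
1. The target is the C6 stearate of (+)-lariciresinol. The ester C6–O bond is made last from free lariciresinol and stearic acid (Mitsunobu); lariciresinol comes from a tetrahydrofuran-3-carbaldehyde by one hydride step that also removes both aryl pivalates.
2. Feature used: in the tetrahydrofuran ring (O1, C2 aryl, C3, C4 benzyl, C5), C5 is an unsubstituted OCH2 and C3 bears the one-carbon oxygenated arm C6. O1, C5, the C4–C5 bond and the C2–C3 bond therefore map onto the formaldehyde acetal of an allylic 1,2-diol.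
3. Key disconnection (C4–C5 and C2–C3): aldehyde ⇒ trans-4-aryl-5-[(E)-3-arylprop-1-enyl]-1,3-dioxolane by Prins cyclisation–pinacol ring contraction. The tetrahydrofuran, the only ring made, forms here via a transient oxane.
4. Dioxolane ⇒ syn hydroxy MOM ether ⇒ cross-metathesis with eugenol pivalate plus asymmetric (Z)-γ-alkoxyallylboration of vanillin pivalate, which sets C2 and the sacrificial carbinol centre.
5. Both phenols travel as pivalates. With an O-alkyl group the C2 aryl would allow benzylic C–O ionisation under SnCl4, which would epimerise C2 of the acetal and erode enantiopurity; the acyloxy group suppresses this and keeps the arenes out of Friedel–Crafts paths.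

Key step: step 7

Remark: the borane made from (+)-α-pinene is taken to deliver the γ-alkoxyallyl group to the Si face of the aldehyde, as it does for allyl and crotyl groups. Ring numbering O1, C2–C5, with C6 the exocyclic carbon on C3, is used throughout.

**Route**

Step 1
Reactants: 1 vanillin
Product: 2 4-formyl-2-methoxyphenyl pivalate
Conditions: PivCl, Et3N, DMAP (cat.), CH2Cl2, 0 °C → rt
Reagents that add atoms: pivaloyl chloride, CC(C)(C)C(=O)Cl
Why: DMAP-catalysed O-acylation of the phenol with an acid chloride leaves the aldehyde untouched and installs the electron-withdrawing, hydride-cleavable protecting group.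

Step 2
Reactants: 3 eugenol
Product: 4 4-allyl-2-methoxyphenyl pivalate
Conditions: PivCl, Et3N, DMAP (cat.), CH2Cl2, 0 °C → rt
Reagents that add atoms: pivaloyl chloride, CC(C)(C)C(=O)Cl
Why: The same phenol O-acylation; the allyl group is inert to these conditions.

Step 3
Reactants: 5 allyl alcohol
Product: 6 3-(methoxymethoxy)prop-1-ene (allyl MOM ether)
Conditions: MOMCl, i-Pr2NEt, CH2Cl2, 0 °C → rt
Reagents that add atoms: chloromethyl methyl ether, COCCl
Why: O-alkylation of a primary alcohol with an α-chloro ether under amine base gives the MOM ether that serves as the γ-alkoxyallyl precursor.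

Step 4
Reactants: 6 3-(methoxymethoxy)prop-1-ene; 2 4-formyl-2-methoxyphenyl pivalate
Product: 10 4-[(1R,2R)-1-hydroxy-2-(methoxymethoxy)but-3-en-1-yl]-2-methoxyphenyl pivalate, via allyllithium 7 (not isolated), via allylborane 8 (not isolated), via borinate 9 (not isolated)
Conditions: 6, s-BuLi, THF, −78 °C; (−)-Ipc2BOMe [from (+)-α-pinene], −78 °C; BF3·OEt2, −78 °C; then 2, −78 °C → rt; HOCH2CH2NH2, Et2O, rt
Reagents that add atoms: none
Why: Brown alkoxyallylboration: lithiation of the allyl ether gives the chelated (Z)-alkoxyallyl anion, borylation and BF3-induced loss of methoxide give the (Z)-γ-alkoxyallylborane, and its closed chair transition state turns Z geometry into the syn (1R,2R) relationship while the isopinocampheyl groups direct attack to the Si face of the aldehyde; the non-oxidative ethanolamine work-up spares the aryl ester.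

Step 5
Reactants: 10 4-[(1R,2R)-1-hydroxy-2-(methoxymethoxy)but-3-en-1-yl]-2-methoxyphenyl pivalate; 4 4-allyl-2-methoxyphenyl pivalate
Product: 11 (1R,2R,3E)-2-(methoxymethoxy)-1,5-bis(3-methoxy-4-pivaloyloxyphenyl)pent-3-en-1-ol
Conditions: second-generation Grubbs catalyst RuCl2(=CHPh)(H2IMes)(PCy3) (5 mol %), 4 (3 equiv), 1,4-benzoquinone (10 mol %), CH2Cl2, 40 °C
Reagents that add atoms: none
Why: Olefin cross-metathesis between a fast-dimerising allylarene used in excess and a hindered allylic ether that does not homodimerise should favour the cross product as the thermodynamically preferred E alkene; benzoquinone suppresses Ru–H double-bond migration and no stereocentre is touched.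

Step 6
Reactants: 11 (1R,2R,3E)-2-(methoxymethoxy)-1,5-bis(3-methoxy-4-pivaloyloxyphenyl)pent-3-en-1-ol
Product: 12 (4R,5R)-4-(3-methoxy-4-pivaloyloxyphenyl)-5-[(E)-3-(3-methoxy-4-pivaloyloxyphenyl)prop-1-en-1-yl]-1,3-dioxolane (trans)
Conditions: TMSOTf (0.2 equiv), 4 Å MS, CH2Cl2, −20 → 0 °C; Et3N
Reagents that add atoms: none
Why: Intramolecular transacetalisation: the Lewis acid ionises the MOM group to an O-methylene oxocarbenium that the neighbouring hydroxyl traps with loss of methanol; no C–O bond at a stereocentre breaks, so the syn diol pattern becomes the trans acetal, and the deactivated aryl group keeps the benzylic alcohol from ionising.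

Step 7
Reactants: 12 (4R,5R)-4-(3-methoxy-4-pivaloyloxyphenyl)-5-[(E)-3-(3-methoxy-4-pivaloyloxyphenyl)prop-1-en-1-yl]-1,3-dioxolane
Product: 14 (2S,3S,4R)-2-(3-methoxy-4-pivaloyloxyphenyl)-4-(3-methoxy-4-pivaloyloxybenzyl)tetrahydrofuran-3-carbaldehyde (2,3-trans-3,4-cis), via 2,3-cis aldehyde 13 (not isolated)
Conditions: SnCl4 (3 equiv), CH2Cl2, −78 → −20 °C; Et3N, −78 °C, then aq. NaHCO3; DBU (0.3 equiv), CH2Cl2, rt
Reagents that add atoms: none
Why: SnCl4 opens the methylene acetal at the allylic oxygen to the O1=C5 oxocarbenium ion, whose E alkene attacks through C4 in a chair Prins closure that is 6-endo with respect to the oxocarbenium and puts positive charge on C3 beside the stannylated carbinol carbon; the ring bond from that carbon to C2 then shifts to C3 (pinacol step), contracting the transient oxane to the tetrahydrofuran and releasing C6 as the formyl group, and a 2-oxonia-Cope shift followed by aldol closure of C3 onto the C2=O1 oxocarbenium would give the same constitution. The closest known reaction type is the Prins cyclisation–pinacol rearrangement of 4-alkenyl-1,3-dioxolanes to 3-acyltetrahydrofurans, here with a formaldehyde acetal and a secondary carbinol so that a formyl group results. C2 is the migrating carbon and keeps its configuration; C4 is set by the chair in which the C2 aryl group and the E-alkene substituent are both equatorial, which places the benzyl group trans to the aryl group; C3 is first formed cis to the aryl group because C2 bonds to the ring face of C3, and DBU then inverts it through the enol to the epimer with the formyl group trans to the directly attached aryl group, which is expected, though not established, to be the more stable one (the minor epimer can be separated and resubmitted). The step needs ring-bond migration to outrun hydride shift and chloride capture at the secondary cation, which the trans acetal secures by placing the O–Sn bond axial and the carbinol hydrogen equatorial, orthogonal to the empty orbital at C3. It also needs the benzylic C2–O bonds to stay intact, which the electron-withdrawing pivalate on the C2 aryl group secures.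

Step 8
Reactants: 14 (2S,3S,4R)-2-(3-methoxy-4-pivaloyloxyphenyl)-4-(3-methoxy-4-pivaloyloxybenzyl)tetrahydrofuran-3-carbaldehyde
Product: 15 (+)-lariciresinol, (2S,3R,4R)-2-(4-hydroxy-3-methoxyphenyl)-4-(4-hydroxy-3-methoxybenzyl)tetrahydrofuran-3-ylmethanol
Conditions: LiAlH4, THF, 0 °C → rt; aq. KNaC4H4O6 (Rochelle salt)
Reagents that add atoms: none
Why: Hydride reduction converts the aldehyde into the primary alcohol (faster than enolisation, so C3 is fixed) and cleaves both aryl pivalates by acyl reduction, while the cold, non-acidic work-up avoids benzylic ionisation of the now electron-rich phenolic ether.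

Step 9
Reactants: 15 (+)-lariciresinol; 16 stearic acid
Product: 17 [(2S,3R,4R)-2-(4-hydroxy-3-methoxyphenyl)-4-(4-hydroxy-3-methoxybenzyl)tetrahydrofuran-3-yl]methyl octadecanoate (target)
Conditions: 16 (1.1 equiv), PPh3, DIAD, THF, 0 °C → rt
Reagents that add atoms: none
Why: Mitsunobu esterification: the phosphonium activates the only aliphatic hydroxyl and the carboxylate, far more acidic than the phenols and hence the pronucleophile formed by the betaine, displaces it at the primary carbon C6, so the phenols stay free (chemoselective Mitsunobu esterification of phenolic alcohols is known) and no stereocentre is involved.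

**Compound list**
1 | vanillin | COc1cc(C=O)ccc1O | starting material
2 | 4-formyl-2-methoxyphenyl pivalate | COc1cc(C=O)ccc1OC(=O)C(C)(C)C | intermediate
3 | eugenol | COc1cc(CC=C)ccc1O | starting material
4 | 4-allyl-2-methoxyphenyl pivalate | COc1cc(CC=C)ccc1OC(=O)C(C)(C)C | intermediate
5 | allyl alcohol | C=CCO | starting material
6 | 3-(methoxymethoxy)prop-1-ene | C=CCOCOC | intermediate
7 | (Z)-3-(methoxymethoxy)allyllithium | [Li]C/C=C\OCOC | intermediate (not isolated)
8 | [(Z)-3-(methoxymethoxy)allyl]diisopinocampheylborane, isopinocampheyl groups from (+)-α-pinene | COCO/C=C\CB([C@@H]1C[C@@H]2C[C@H]([C@H]1C)C2(C)C)[C@@H]1C[C@@H]2C[C@H]([C@H]1C)C2(C)C | intermediate (not isolated)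
9 | O-diisopinocampheylboryl derivative (borinate) of 10 | B([C@@H]1C[C@@H]2C[C@H]([C@H]1C)C2(C)C)([C@@H]1C[C@@H]2C[C@H]([C@H]1C)C2(C)C)O[C@@H]([C@H](OCOC)C=C)c1ccc(OC(=O)C(C)(C)C)c(OC)c1 | intermediate (not isolated)
10 | 4-[(1R,2R)-1-hydroxy-2-(methoxymethoxy)but-3-en-1-yl]-2-methoxyphenyl pivalate | O[C@@H]([C@H](OCOC)C=C)c1ccc(OC(=O)C(C)(C)C)c(OC)c1 | intermediate
11 | (1R,2R,3E)-2-(methoxymethoxy)-1,5-bis(3-methoxy-4-pivaloyloxyphenyl)pent-3-en-1-ol | O[C@@H]([C@H](OCOC)/C=C/Cc1ccc(OC(=O)C(C)(C)C)c(OC)c1)c1ccc(OC(=O)C(C)(C)C)c(OC)c1 | intermediate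
12 | (4R,5R)-4-(3-methoxy-4-pivaloyloxyphenyl)-5-[(E)-3-(3-methoxy-4-pivaloyloxyphenyl)prop-1-en-1-yl]-1,3-dioxolane | C1O[C@@H]([C@H](O1)/C=C/Cc2ccc(OC(=O)C(C)(C)C)c(OC)c2)c2ccc(OC(=O)C(C)(C)C)c(OC)c2 | intermediate (key-step precursor)
13 | (2S,3R,4R)-2-(3-methoxy-4-pivaloyloxyphenyl)-4-(3-methoxy-4-pivaloyloxybenzyl)tetrahydrofuran-3-carbaldehyde (2,3-cis-3,4-trans) | O=C[C@@H]1[C@@H](Cc2ccc(OC(=O)C(C)(C)C)c(OC)c2)CO[C@@H]1c1ccc(OC(=O)C(C)(C)C)c(OC)c1 | intermediate (not isolated)
14 | (2S,3S,4R)-2-(3-methoxy-4-pivaloyloxyphenyl)-4-(3-methoxy-4-pivaloyloxybenzyl)tetrahydrofuran-3-carbaldehyde (2,3-trans-3,4-cis) | O=C[C@H]1[C@@H](Cc2ccc(OC(=O)C(C)(C)C)c(OC)c2)CO[C@@H]1c1ccc(OC(=O)C(C)(C)C)c(OC)c1 | intermediate (key-step product)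
15 | (+)-lariciresinol | OC[C@H]1[C@@H](Cc2ccc(O)c(OC)c2)CO[C@@H]1c1ccc(O)c(OC)c1 | intermediate
16 | stearic acid | CCCCCCCCCCCCCCCCCC(=O)O | starting material
17 | [(2S,3R,4R)-2-(4-hydroxy-3-methoxyphenyl)-4-(4-hydroxy-3-methoxybenzyl)tetrahydrofuran-3-yl]methyl octadecanoate | CCCCCCCCCCCCCCCCCC(=O)OC[C@H]1[C@@H](Cc2ccc(O)c(OC)c2)CO[C@@H]1c1ccc(O)c(OC)c1 | target

**Step count**
Total steps: 9. Longest linear sequence: 7 (steps 1, 4, 5, 6, 7, 8, 9 from vanillin; equally 3, 4, 5, 6, 7, 8, 9 from allyl alcohol).

**Steps most likely to fail**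

Step 7. The formaldehyde acetal may ionise sluggishly or unproductively. The secondary cation at C3 may be diverted by chloride capture, hydride shift from the carbinol carbon or arylation before the ring bond migrates. The C3 equilibration may also favour the wanted epimer only weakly. Fallback (radical ring construction, sets out from 2 and comes back at 15): vinylmagnesium bromide (THF, −78 °C) converts 2 into the racemic allylic alcohol F1. Sharpless kinetic resolution with epoxidation [Ti(OiPr)4, D-(−)-diisopropyl tartrate, t-BuOOH (0.5 equiv), 4 Å MS, CH2Cl2, −20 °C] should epoxidise the (S)-enantiomer to the erythro epoxy alcohol F2. The unreacted (R)-alcohol is converted by PBr3, with allylic transposition, into the (E)-cinnamyl bromide F3. Ag2O-promoted etherification of F2 with F3 (no free alkoxide, so no Payne rearrangement) gives the epoxy ether F4. Cp2TiCl (from Cp2TiCl2 and Zn, THF, rt) opens the epoxide homolytically to the C3 radical, which closes 5-exo onto the cinnamyl alkene; reduction and protonation of the benzylic radical then give lariciresinol dipivalate F5. The 2,3-trans-3,4-cis pattern is the expected kinetic outcome of the chair-like radical transition state, so this route does not depend on the C3 equilibrium. LiAlH4 removes the pivalates to reach 15.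

Step 5. Ruthenium hydride may migrate the double bond of the allylarene into conjugation, the partners may homodimerise, and E selectivity may be incomplete; any Z alkene would be carried into the C4 epimer. Fallback (sets out from 10 and comes back at 11): cross-metathesis of 10 with vinylboronic acid pinacol ester (second-generation Grubbs catalyst, CH2Cl2, 40 °C), a partner that cannot isomerise and should be strongly E-selective, gives the alkenylboronate F6. Separately, NaBH4 reduces 2 to the benzylic alcohol F7 and PBr3 converts it into the benzylic bromide F8. Suzuki–Miyaura coupling of F6 with F8 [PdCl2(dppf), K3PO4, THF–H2O, 40 °C] forms the C(sp2)–CH2Ar bond and delivers 11.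

Step 9. The phenols may be alkylated or acylated in competition, and substitution at the β-branched primary carbon may be slow enough for phenol side reactions to matter. Fallback (sets out from 15 and comes back at 17): lipase-catalysed transesterification with commercial vinyl stearate (immobilised Candida antarctica lipase B, t-BuOMe, 45 °C), which acylates aliphatic primary hydroxyls and leaves phenols free; no new compound is involved.

**Further compounds**
F1 | step 7 | rac-4-(1-hydroxyprop-2-en-1-yl)-2-methoxyphenyl pivalate | OC(C=C)c1ccc(OC(=O)C(C)(C)C)c(OC)c1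
F2 | step 7 | 4-{(R)-hydroxy[(S)-oxiran-2-yl]methyl}-2-methoxyphenyl pivalate | O[C@@H]([C@@H]1CO1)c1ccc(OC(=O)C(C)(C)C)c(OC)c1
F3 | step 7 | 4-[(E)-3-bromoprop-1-en-1-yl]-2-methoxyphenyl pivalate | BrC/C=C/c1ccc(OC(=O)C(C)(C)C)c(OC)c1
F4 | step 7 | (E)-3-(3-methoxy-4-pivaloyloxyphenyl)allyl ether of F2 | C(/C=C/c1ccc(OC(=O)C(C)(C)C)c(OC)c1)O[C@@H]([C@@H]1CO1)c1ccc(OC(=O)C(C)(C)C)c(OC)c1
F5 | step 7 | (+)-lariciresinol 4,4'-dipivalate | OC[C@H]1[C@@H](Cc2ccc(OC(=O)C(C)(C)C)c(OC)c2)CO[C@@H]1c1ccc(OC(=O)C(C)(C)C)c(OC)c1
F6 | step 5 | 4-[(1R,2R,3E)-1-hydroxy-2-(methoxymethoxy)-4-(4,4,5,5-tetramethyl-1,3,2-dioxaborolan-2-yl)but-3-en-1-yl]-2-methoxyphenyl pivalate | O[C@@H]([C@H](OCOC)/C=C/B1OC(C)(C)C(C)(C)O1)c1ccc(OC(=O)C(C)(C)C)c(OC)c1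
F7 | step 5 | 4-(hydroxymethyl)-2-methoxyphenyl pivalate | OCc1ccc(OC(=O)C(C)(C)C)c(OC)c1
F8 | step 5 | 4-(bromomethyl)-2-methoxyphenyl pivalate | BrCc1ccc(OC(=O)C(C)(C)C)c(OC)c1
F0 | step 9 | none | none
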